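## Retrosynthetic overview

1. The hydroperoxide is made last by a Schenck ene reaction on the C6′=C7′ alkene; the two tertiary carbinols (C7, C1′) come together from two exocyclic methylene groups by oxymercuration.
2. The CH2–CH2 bridge is cut in the middle: Giese coupling of a right-half C5′–CH2 iodide with a left-half 6-methylidene-7-ketone.
3. Left half, key step: a monocyclic cyclopentane bis-epoxide gives, in one BF3 operation, the oxepane (O1–C2 closure) and the cyclohexanone, by shift of C5a from C7 to the oxirane carbon C6 (cyclopentane C5a–C7–C8–C9–C9a becomes the six-membered ring). The enabling feature is the array C7 (oxygen-bearing) – C6 (CH carrying the bridge carbon) – C5a (quaternary) in the carbocycle, a semipinacol retron, beside the O1–C2(Me)2–C3H(OH) unit of the oxepane, an endo epoxide-opening retron.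
4. The cyclopentane comes from 2-methylcyclopentane-1,3-dione, acrolein and a Wittig reaction; C5a and C9a are set by enzymatic desymmetrisation, C3 by Shi epoxidation.
5. Right half: Diels–Alder reaction of isoprene with 4,4-dimethylcyclohexenone gives the cis-decalin; ene/Kornblum–DeLaMare gives the enone; conjugate addition sets C5′. Ring order: left, cyclopentane (bought), then oxepane and cyclohexane together (step 7); right, the CMe2 ring is bought and the cyclohexene ring is made by cycloaddition.

Key step: step 7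

Remark: left-half atoms carry 1-benzoxepine locants (O1, C2–C5, C5a, C6–C9, C9a), right-half atoms primed naphthalene locants (C1′ carbinol, C4′ CMe2, C5′ bridge carbon, C6′ methyl-bearing, C7′ hydroperoxy-bearing); stereocentres that are erased later are carried as epimer mixtures and drawn without configuration.

## Route

Step 1
Reactants: 1 2-methylcyclopentane-1,3-dione; 2 acrolein
Product: 3 3-(1-methyl-2,5-dioxocyclopentyl)propanal
Conditions: H2O, rt
Reagents that add atoms: none
Why: Michael addition of the acidic cyclic 1,3-dione to acrolein in water builds the quaternary carbon (future C5a) without O-alkylation.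

Step 2
Reactants: 3 3-(1-methyl-2,5-dioxocyclopentyl)propanal
Product: 4 2-methyl-2-(4-methylpent-3-en-1-yl)cyclopentane-1,3-dione
Conditions: iPrPPh3I, n-BuLi, THF, 0 °C; then 3, −78 °C → rt
Reagents that add atoms: isopropyltriphenylphosphonium iodide, CC(C)[P+](c1ccccc1)(c1ccccc1)c1ccccc1.[I-]
Why: Wittig olefination with the non-stabilised isopropylidene ylide takes the aldehyde far faster than the two neopentyl-type ring ketones and installs the trisubstituted alkene that becomes C2–C3.

Step 3
Reactants: 4 2-methyl-2-(4-methylpent-3-en-1-yl)cyclopentane-1,3-dione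
Product: 5 (2R,3S)-3-hydroxy-2-methyl-2-(4-methylpent-3-en-1-yl)cyclopentan-1-one
Conditions: ketoreductase (NADPH-dependent, selected from a panel for the 2R,3S product), NADP+ (cat.), iPrOH, phosphate buffer pH 7, 30 °C
Reagents that add atoms: none
Why: desymmetrising reduction by a ketoreductase (alcohol dehydrogenase class) differentiates the enantiotopic carbonyl groups and delivers hydride so that the hydroxyl is cis to the methyl group, which sets C9a (S) and the quaternary C5a in one event under enzyme control.

Step 4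
Reactants: 5 (2R,3S)-3-hydroxy-2-methyl-2-(4-methylpent-3-en-1-yl)cyclopentan-1-one
Product: 6 (2R,3S)-2-{2-[(2S)-3,3-dimethyloxiran-2-yl]ethyl}-3-hydroxy-2-methylcyclopentan-1-one
Conditions: ent-Shi ketone (L-fructose-derived, 30 mol%), KHSO5 (as Oxone), K2CO3, Bu4NHSO4, MeCN–(MeO)2CH2–aq. Na2B4O7 buffer (pH 10.5), 0 °C
Reagents that add atoms: potassium peroxymonosulfate, [K+].[O-]S(=O)(=O)OO
Why: Shi epoxidation (chiral dioxirane, spiro transition state) of the trisubstituted alkene should give the (S)-oxirane under reagent control at a pH where the hydroxy ketone and the epoxide are stable; this carbon becomes C3.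

Step 5
Reactants: 6 (2R,3S)-2-{2-[(2S)-3,3-dimethyloxiran-2-yl]ethyl}-3-hydroxy-2-methylcyclopentan-1-one
Product: 8 (1S,2R)-2-{2-[(2S)-3,3-dimethyloxiran-2-yl]ethyl}-3-ethenyl-2-methyl-3-[(trimethylsilyl)oxy]cyclopentan-1-ol (C3 epimers), via bis-silyl ether 7 (not isolated)
Conditions: vinylMgBr (3 equiv), THF, −78 °C; Me3SiCl, −78 °C → rt; then K2CO3 (cat.), MeOH, 0 °C
Reagents that add atoms: vinylmagnesium bromide, C=C[Mg]Br; chlorotrimethylsilane, C[Si](C)(C)Cl
Why: Grignard 1,2-addition to the ketone, silylation of both alkoxides and selective methanolysis of the less hindered secondary silyl ether leave the tertiary oxygen capped and the secondary hydroxyl free; the new carbinol carbon becomes the carbonyl carbon in step 7, so its configuration is of no consequence.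

Step 6
Reactants: 8 (1S,2R)-2-{2-[(2S)-3,3-dimethyloxiran-2-yl]ethyl}-3-ethenyl-2-methyl-3-[(trimethylsilyl)oxy]cyclopentan-1-ol
Product: 9 (1S,2R)-2-{2-[(2S)-3,3-dimethyloxiran-2-yl]ethyl}-2-methyl-3-(oxiran-2-yl)-3-[(trimethylsilyl)oxy]cyclopentan-1-ol (epimers at C3 and at the new oxirane carbon)
Conditions: dimethyldioxirane, acetone, 0 °C
Reagents that add atoms: dimethyldioxirane, CC1(C)OO1
Why: epoxidation of the monosubstituted alkene with the neutral dioxirane keeps the acid-labile epoxy alcohol and the silyl ether intact; the configuration of the new oxirane carbon does not matter because it becomes the epimerisable C6.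

Step 7
Reactants: 9 (1S,2R)-2-{2-[(2S)-3,3-dimethyloxiran-2-yl]ethyl}-2-methyl-3-(oxiran-2-yl)-3-[(trimethylsilyl)oxy]cyclopentan-1-ol
Product: 11 (3S,5aS,9aS)-3-hydroxy-6-(hydroxymethyl)-2,2,5a-trimethyloctahydro-1-benzoxepin-7(2H)-one (C6 epimers), via oxepane-fused cyclopentane 10 (not isolated)
Conditions: BF3·OEt2 (2.5 equiv), CH2Cl2, −78 → −20 °C; then aq. NaHCO3
Reagents that add atoms: none
Why: BF3 first activates the trisubstituted epoxide, whose tertiary carbon (future C2) is attacked by the free secondary hydroxyl in a 7-endo-tet closure with retention at C3, which forms the oxepane by C–O bond formation, trans-fused to the five-membered ring (10); BF3 then opens the oxirane next to the silylated tertiary carbinol, and the C7–C5a bond, anti to the breaking C–O bond, shifts to the oxirane CH with retention at the migrating C5a, so that C7 becomes the ketone, the silyl group leaves as Me3SiF and the cyclopentane becomes the cyclohexanone by ring expansion by one carbon. The closest known reaction types are the Lewis-acid semipinacol rearrangement of 2,3-epoxy silyl ethers to β-hydroxy ketones, including cyclopentanol-to-cyclohexanone ring enlargement, and the endo-selective acid-promoted opening of trisubstituted epoxides by hydroxyl groups. No lasting stereocentre is created: C3 comes from the Shi epoxide, C5a and C9a from the enzymatic reduction and are not touched, and C6 (formed with inversion at the oxirane carbon) is epimerisable and is erased in step 8, which is why all epimers of 9 converge. The selectivities needed are endo over exo opening, secured by the cation-stabilising tertiary C2 and by the strain of the trans-fused six–five alternative; migration of the quaternary C5a rather than the C8 methylene, secured by the higher migratory aptitude of the more substituted carbon; and silence of the tertiary oxygen toward the trisubstituted epoxide, secured by its silyl cap.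

Step 8
Reactants: 11 (3S,5aS,9aS)-3-hydroxy-6-(hydroxymethyl)-2,2,5a-trimethyloctahydro-1-benzoxepin-7(2H)-one
Product: 13 (3S,5aS,9aS)-3-hydroxy-2,2,5a-trimethyl-6-methylideneoctahydro-1-benzoxepin-7(2H)-one, via primary mesylate 12 (not isolated)
Conditions: MsCl (1.05 equiv), Et3N, CH2Cl2, −40 °C; then DBU, 0 °C
Reagents that add atoms: none
Why: chemoselective mesylation of the primary hydroxyl (the C3 hydroxyl is secondary and flanked by the gem-dimethyl carbon) and E1cB elimination of the β-mesyloxy ketone give the α-methylene ketone and remove the C6 stereocentre.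

Step 9
Reactants: 14 4,4-dimethylcyclohex-2-en-1-one; 15 isoprene
Product: 16 (4aR,8aS)-4,4,6-trimethyl-3,4,4a,5,8,8a-hexahydronaphthalen-1(2H)-one
Conditions: B-(o-tolyl)oxazaborolidinium triflimide from α,α-diphenylprolinol (20 mol%; the catalyst antipode that gives 4aR,8aS), CH2Cl2, −20 °C
Reagents that add atoms: none
Why: enantioselective Diels–Alder reaction under chiral Lewis acid catalysis: suprafacial addition to the cis dienophile gives the cis ring fusion, the methyl group ends para to the carbonyl-bearing carbon as is usual for isoprene, and the catalyst sets the absolute configuration of C4a′ and C8a′.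

Step 10
Reactants: 16 (4aR,8aS)-4,4,6-trimethyl-3,4,4a,5,8,8a-hexahydronaphthalen-1(2H)-one
Product: 17 (4aR,8aS)-4,4,6-trimethyl-1-methylidene-1,2,3,4,4a,5,8,8a-octahydronaphthalene
Conditions: Zn, CH2Br2, TiCl4, THF–CH2Cl2, 0 °C → rt
Reagents that add atoms: dibromomethane, BrCBr
Why: Takai–Lombardo methylenation is non-basic and should not epimerise the cis ring fusion next to the carbonyl group; the exocyclic alkene masks the later tertiary carbinol at C1′.

Step 11
Reactants: 17 (4aR,8aS)-4,4,6-trimethyl-1-methylidene-1,2,3,4,4a,5,8,8a-octahydronaphthalene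
Product: 21 (4aR,8aS)-3,5,5-trimethyl-8-methylidene-4a,5,6,7,8,8a-hexahydronaphthalen-2(1H)-one, via endocyclic hydroperoxide 18 (not isolated), via exocyclic hydroperoxide 19 (not isolated), via exo-methylene ketone 20 (not isolated)
Conditions: O2, tetraphenylporphyrin (cat.), visible light, CH2Cl2, 0 °C; then Ac2O, pyridine, DMAP (cat.), rt; then DBU, rt
Reagents that add atoms: oxygen, O=O
Why: Schenck ene reaction of singlet oxygen with the trisubstituted ring alkene (much faster than with the 1,1-disubstituted exocyclic alkene), Kornblum–DeLaMare dehydration of the secondary allylic hydroperoxides and base isomerisation of the exocyclic enone into the ring converge both C7′-oxygenated ene products on one enone, while the tertiary C6′ hydroperoxide regioisomer is inert to these conditions and is removed.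

Step 12
Reactants: 21 (4aR,8aS)-3,5,5-trimethyl-8-methylidene-4a,5,6,7,8,8a-hexahydronaphthalen-2(1H)-one
Product: 22 (4R,4aS,8aS)-4-{[dimethyl(propan-2-yloxy)silyl]methyl}-3,5,5-trimethyl-8-methylidene-1,4,4a,5,6,7,8,8a-octahydronaphthalen-2-yl trifluoromethanesulfonate
Conditions: (iPrO)Me2SiCH2MgCl, CuBr·SMe2 (20 mol%), THF, −78 → −30 °C; then PhNTf2, −78 °C → rt
Reagents that add atoms: {[dimethyl(propan-2-yloxy)silyl]methyl}magnesium chloride, CC(C)O[Si](C)(C)C[Mg]Cl; N-phenylbis(trifluoromethanesulfonimide), O=S(=O)(N(c1ccccc1)S(=O)(=O)C(F)(F)F)C(F)(F)F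
Why: copper-catalysed conjugate addition of the hydroxymethyl-equivalent Grignard reagent should occur anti to the adjacent C4a′–C4′ bond, on the convex face of the cis-fused bicycle, which sets C5′ with the new carbon cis to the ring-fusion hydrogens, and the magnesium enolate is trapped regiospecifically as the vinyl triflate.

Step 13
Reactants: 22 (4R,4aS,8aS)-4-{[dimethyl(propan-2-yloxy)silyl]methyl}-3,5,5-trimethyl-8-methylidene-1,4,4a,5,6,7,8,8a-octahydronaphthalen-2-yl trifluoromethanesulfonate
Product: 23 dimethyl(propan-2-yloxy){[(1R,4aS,8aS)-2,8,8-trimethyl-5-methylidene-1,4,4a,5,6,7,8,8a-octahydronaphthalen-1-yl]methyl}silane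
Conditions: Pd(OAc)2 (5 mol%), PPh3, HCO2H, Bu3N, DMF, 60 °C
Reagents that add atoms: none
Why: palladium-catalysed formate reduction of the vinyl triflate replaces oxygen by hydrogen and fixes the ring double bond at C6′–C7′ without touching C5′.

Step 14
Reactants: 23 dimethyl(propan-2-yloxy){[(1R,4aS,8aS)-2,8,8-trimethyl-5-methylidene-1,4,4a,5,6,7,8,8a-octahydronaphthalen-1-yl]methyl}silane
Product: 24 [(1R,4aS,8aS)-2,8,8-trimethyl-5-methylidene-1,4,4a,5,6,7,8,8a-octahydronaphthalen-1-yl]methanol
Conditions: 30% H2O2, KF, KHCO3, THF–MeOH, rt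
Reagents that add atoms: hydrogen peroxide, OO
Why: Tamao oxidation converts the alkoxysilane into the primary alcohol and leaves both alkenes untouched.

Step 15
Reactants: 24 [(1R,4aS,8aS)-2,8,8-trimethyl-5-methylidene-1,4,4a,5,6,7,8,8a-octahydronaphthalen-1-yl]methanol
Product: 25 (1R,4aS,8aS)-1-(iodomethyl)-2,8,8-trimethyl-5-methylidene-1,4,4a,5,6,7,8,8a-octahydronaphthalene
Conditions: I2, PPh3, imidazole, CH2Cl2, 0 °C
Reagents that add atoms: iodine, II
Why: Appel-type iodination of the primary alcohol under neutral conditions gives the radical precursor.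

Step 16
Reactants: 25 (1R,4aS,8aS)-1-(iodomethyl)-2,8,8-trimethyl-5-methylidene-1,4,4a,5,6,7,8,8a-octahydronaphthalene; 13 (3S,5aS,9aS)-3-hydroxy-2,2,5a-trimethyl-6-methylideneoctahydro-1-benzoxepin-7(2H)-one
Product: 26 (3S,5aS,6S,9aS)-3-hydroxy-2,2,5a-trimethyl-6-[2-(right-half unit of 25, CH2 in place of CH2I)ethyl]octahydro-1-benzoxepin-7(2H)-one
Conditions: (Me3Si)3SiH, AIBN (cat.), toluene, 80 °C, slow addition of 25; then DBU (cat.), CH2Cl2, rt
Reagents that add atoms: none
Why: Giese reaction: the silyl radical abstracts iodine, the nucleophilic primary radical adds to the terminus of the α-methylene ketone and the α-keto radical is reduced by the silane; base equilibration then places the side chain at C6 equatorial, cis to the 5a-methyl group, which is both the thermodynamic and the target configuration.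

Step 17
Reactants: 26 coupled ketone
Product: 27 the 7-methylidene analogue of 26 (both exocyclic methylene groups in place, configuration as in 26)
Conditions: Ph3PCH3Br, KOtBu, toluene, 80 °C
Reagents that add atoms: methyltriphenylphosphonium bromide, C[P+](c1ccccc1)(c1ccccc1)c1ccccc1.[Br-]
Why: Wittig methylenation of the hindered ketone; the enolisable C6 is already at its thermodynamic configuration and the right half has no base-sensitive centre.

Step 18
Reactants: 27 bis(methylidene) compound
Product: 29 (3S,5aS,6S,7S,9aS)-6-{2-[(1S-carbinol, 4a′R, 5′R, 8a′S)-1-hydroxy-1,4,4,6-tetramethyl-1,2,3,4,4a,5,8,8a-octahydronaphthalen-5-yl]ethyl}-2,2,5a,7-tetramethyldecahydro-1-benzoxepine-3,7-diol, via bis(acetoxymercurio) diol 28 (not isolated)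
Conditions: Hg(OAc)2 (2.2 equiv), THF–H2O, 0 °C; then NaBH4, aq. NaOH, 0 °C
Reagents that add atoms: water, O
Why: Markovnikov oxymercuration–demercuration is far faster for the two 1,1-disubstituted exocyclic alkenes than for the trisubstituted ring alkene; water should attack C7 equatorially because the axial path is blocked by the syn-axial 5a-methyl group, and C1′ on the convex face (cis to the ring-fusion hydrogens), which sets both tertiary carbinol centres under substrate control.

Step 19
Reactants: 29 triol with the C6′=C7′ alkene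
Product: 30 target
Conditions: O2, tetraphenylporphyrin (cat.), visible light, CH2Cl2, −20 °C
Reagents that add atoms: oxygen, O=O
Why: Schenck ene reaction: singlet oxygen adds to C7′ and takes the allylic hydrogen at C5′ suprafacially, moving the double bond to C5′–C6′; since that hydrogen lies on the face opposite to the ring-fusion hydrogens (the side chain was placed on the convex face in step 12), the hydroperoxide should form with the (7′R) configuration.

## Compound list

1 | 2-methylcyclopentane-1,3-dione | CC1C(=O)CCC1=O | starting material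
2 | acrolein | C=CC=O | starting material
3 | 3-(1-methyl-2,5-dioxocyclopentyl)propanal | CC1(CCC=O)C(=O)CCC1=O | intermediate
4 | 2-methyl-2-(4-methylpent-3-en-1-yl)cyclopentane-1,3-dione | CC(C)=CCCC1(C)C(=O)CCC1=O | intermediate
5 | (2R,3S)-3-hydroxy-2-methyl-2-(4-methylpent-3-en-1-yl)cyclopentan-1-one | O=C1[C@](C)(CCC=C(C)C)[C@@H](O)CC1 | intermediate
6 | (2R,3S)-2-{2-[(2S)-3,3-dimethyloxiran-2-yl]ethyl}-3-hydroxy-2-methylcyclopentan-1-one | O=C1[C@](C)(CC[C@@H]2OC2(C)C)[C@@H](O)CC1 | intermediate
7 | bis(trimethylsilyl) ether of the vinyl diol (C3 epimers), not isolated | C=CC1(O[Si](C)(C)C)[C@](C)(CC[C@@H]2OC2(C)C)[C@@H](O[Si](C)(C)C)CC1 | intermediate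
8 | (1S,2R)-2-{2-[(2S)-3,3-dimethyloxiran-2-yl]ethyl}-3-ethenyl-2-methyl-3-[(trimethylsilyl)oxy]cyclopentan-1-ol (C3 epimers) | C=CC1(O[Si](C)(C)C)[C@](C)(CC[C@@H]2OC2(C)C)[C@@H](O)CC1 | intermediate
9 | (1S,2R)-2-{2-[(2S)-3,3-dimethyloxiran-2-yl]ethyl}-2-methyl-3-(oxiran-2-yl)-3-[(trimethylsilyl)oxy]cyclopentan-1-ol (epimers at C3 and oxirane carbon) | C1OC1C2(O[Si](C)(C)C)[C@](C)(CC[C@@H]3OC3(C)C)[C@@H](O)CC2 | intermediate
10 | (3S,5aR,8aS)-2,2,5a-trimethyl-6-(oxiran-2-yl)-6-[(trimethylsilyl)oxy]octahydro-2H-cyclopenta[b]oxepin-3-ol, not isolated | C1OC1C2(O[Si](C)(C)C)[C@]3(C)CC[C@H](O)C(C)(C)O[C@H]3CC2 | intermediate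
11 | (3S,5aS,9aS)-3-hydroxy-6-(hydroxymethyl)-2,2,5a-trimethyloctahydro-1-benzoxepin-7(2H)-one (C6 epimers) | OCC2[C@]3(C)CC[C@H](O)C(C)(C)O[C@H]3CCC2=O | intermediate
12 | primary mesylate of 11, not isolated | CS(=O)(=O)OCC2[C@]3(C)CC[C@H](O)C(C)(C)O[C@H]3CCC2=O | intermediate
13 | (3S,5aS,9aS)-3-hydroxy-2,2,5a-trimethyl-6-methylideneoctahydro-1-benzoxepin-7(2H)-one | C=C2[C@]3(C)CC[C@H](O)C(C)(C)O[C@H]3CCC2=O | intermediate
14 | 4,4-dimethylcyclohex-2-en-1-one | CC1(C)CCC(=O)C=C1 | starting material
15 | isoprene | CC(=C)C=C | starting material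
16 | (4aR,8aS)-4,4,6-trimethyl-3,4,4a,5,8,8a-hexahydronaphthalen-1(2H)-one (cis-fused) | CC1=CC[C@@H]2C(=O)CCC(C)(C)[C@@H]2C1 | intermediate
17 | (4aR,8aS)-4,4,6-trimethyl-1-methylidene-1,2,3,4,4a,5,8,8a-octahydronaphthalene | CC1=CC[C@@H]2C(=C)CCC(C)(C)[C@@H]2C1 | intermediate
18 | (4aR,8aS)-3,5,5-trimethyl-8-methylidene-1,2,4a,5,6,7,8,8a-octahydronaphthalen-2-yl hydroperoxide (C2 epimers), not isolated | CC1=C[C@H]2C(C)(C)CCC(=C)[C@H]2CC1OO | intermediate
19 | (4aR,8aS)-5,5-dimethyl-3,8-dimethylidenedecahydronaphthalen-2-yl hydroperoxide (C2 epimers), not isolated | C=C1C[C@H]2C(C)(C)CCC(=C)[C@H]2CC1OO | intermediate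
20 | (4aR,8aS)-5,5-dimethyl-3,8-dimethylideneoctahydronaphthalen-2(1H)-one, not isolated | C=C1C[C@H]2C(C)(C)CCC(=C)[C@H]2CC1=O | intermediate
21 | (4aR,8aS)-3,5,5-trimethyl-8-methylidene-4a,5,6,7,8,8a-hexahydronaphthalen-2(1H)-one | CC1=C[C@H]2C(C)(C)CCC(=C)[C@H]2CC1=O | intermediate
22 | (4R,4aS,8aS)-4-{[dimethyl(propan-2-yloxy)silyl]methyl}-3,5,5-trimethyl-8-methylidene-1,4,4a,5,6,7,8,8a-octahydronaphthalen-2-yl trifluoromethanesulfonate | CC1=C(OS(=O)(=O)C(F)(F)F)C[C@@H]2C(=C)CCC(C)(C)[C@@H]2[C@H]1C[Si](C)(C)OC(C)C | intermediate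
23 | dimethyl(propan-2-yloxy){[(1R,4aS,8aS)-2,8,8-trimethyl-5-methylidene-1,4,4a,5,6,7,8,8a-octahydronaphthalen-1-yl]methyl}silane | CC1=CC[C@@H]2C(=C)CCC(C)(C)[C@@H]2[C@H]1C[Si](C)(C)OC(C)C | intermediate
24 | [(1R,4aS,8aS)-2,8,8-trimethyl-5-methylidene-1,4,4a,5,6,7,8,8a-octahydronaphthalen-1-yl]methanol | CC1=CC[C@@H]2C(=C)CCC(C)(C)[C@@H]2[C@H]1CO | intermediate
25 | (1R,4aS,8aS)-1-(iodomethyl)-2,8,8-trimethyl-5-methylidene-1,4,4a,5,6,7,8,8a-octahydronaphthalene | CC1=CC[C@@H]2C(=C)CCC(C)(C)[C@@H]2[C@H]1CI | intermediate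
26 | coupled ketone: (3S,5aS,6S,9aS)-3-hydroxy-2,2,5a-trimethyl-6-[2-(right-half unit configured as in 25)ethyl]octahydro-1-benzoxepin-7(2H)-one | CC1=CC[C@@H]2C(=C)CCC(C)(C)[C@@H]2[C@H]1CC[C@H]3[C@]4(C)CC[C@H](O)C(C)(C)O[C@H]4CCC3=O | intermediate
27 | 7-methylidene analogue of 26 (bis-exocyclic methylene compound) | CC1=CC[C@@H]2C(=C)CCC(C)(C)[C@@H]2[C@H]1CC[C@H]3[C@]4(C)CC[C@H](O)C(C)(C)O[C@H]4CCC3=C | intermediate
28 | bis(acetoxymercuriomethyl) diol from 27, not isolated | CC1=CC[C@@H]2[C@@](C[Hg]OC(C)=O)(O)CCC(C)(C)[C@@H]2[C@H]1CC[C@H]3[C@]4(C)CC[C@H](O)C(C)(C)O[C@H]4CC[C@]3(C[Hg]OC(C)=O)O | intermediate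
29 | triol with C6′=C7′ alkene and (5′R)-CH (deoxy, alkene-shifted precursor of the target) | CC1=CC[C@@H]2[C@@](C)(O)CCC(C)(C)[C@@H]2[C@H]1CC[C@H]3[C@]4(C)CC[C@H](O)C(C)(C)O[C@H]4CC[C@]3(C)O | intermediate
30 | (3S,5aS,6S,7S,9aS)-6-{2-[(1S,4aR,7R,8aS)-7-hydroperoxy-1-hydroxy-1,4,4,6-tetramethyl-1,2,3,4,4a,7,8,8a-octahydronaphthalen-5-yl]ethyl}-2,2,5a,7-tetramethyldecahydro-1-benzoxepine-3,7-diol | CC1=C(CC[C@H]2[C@]3(C)CC[C@H](O)C(C)(C)O[C@H]3CC[C@]2(C)O)[C@@H]2[C@H](C[C@H]1OO)[C@@](C)(O)CCC2(C)C | target

## Step count and risks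

Total: 19 steps. Longest linear sequence: 12 steps (steps 1–8, then 16–19).

**Step 7.** The two epoxide openings may interfere: closure in the exo mode to a tetrahydropyran, or capture of the trisubstituted epoxide by the silylated oxygen. Less likely, the C8 methylene may shift in place of C5a. The fallback separates the two events and runs the ring expansion on a rigid bicycle with a free tertiary alcohol. It sets out from 6: camphorsulfonic acid in CH2Cl2 at 0 °C closes the oxepane to the bicyclic oxepane ketone F1; vinylMgBr in THF gives the tertiary allylic alcohol F2; hydroxyl-directed epoxidation with VO(acac)2 and t-BuOOH gives the epoxy alcohol F3; ZnBr2 in CH2Cl2 then brings about the semipinacol ring expansion alone, in which shift of C5a also relieves the trans-fused five–seven strain. The fallback comes back to the route at 11.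

**Step 19.** Singlet oxygen may approach the less hindered face, where C5′ carries no hydrogen, and take a methyl or C8′ hydrogen instead, which would give regioisomeric hydroperoxides. The fallback changes from the pericyclic to a radical-chain oxygenation. It sets out from 29: N-hydroxyphthalimide (cat.), O2, MeCN, 40 °C. The N-oxyl radical abstracts the weakest C–H bond, the tertiary allylic one at C5′; the allyl radical traps O2 at C5′ or C7′, and the tertiary C5′ hydroperoxide F4 passes to the tetrasubstituted alkene by allylperoxyl (Schenck) rearrangement. The facial outcome at C7′ is then set by oxygen capture and not by the position of the hydrogen, so 30 is expected together with the C7′ epimer F5, to be separated by HPLC. The fallback comes back to the route at 30.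

**Step 9.** The γ,γ-disubstituted enone is a sluggish dienophile, so turnover and face selection under the chiral catalyst may be poor. The fallback sets the absolute configuration by resolution instead of catalysis. It sets out from 14 and 15: AlCl3 (cat.), toluene, rt gives 16 as the racemate, that is, together with the enantiomer F6. A ketoreductase chosen to accept only F6 reduces it to the alcohol F7, and unreacted 16 is separated by chromatography. The fallback comes back to the route at 16.

## Further compounds

F1 | step 7 | (3S,5aR,8aS)-3-hydroxy-2,2,5a-trimethyloctahydro-6H-cyclopenta[b]oxepin-6-one | O=C2[C@]3(C)CC[C@H](O)C(C)(C)O[C@H]3CC2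
F2 | step 7 | (3S,5aR,8aS)-6-ethenyl-2,2,5a-trimethyloctahydro-2H-cyclopenta[b]oxepine-3,6-diol (C6 epimers) | C=CC2(O)[C@]3(C)CC[C@H](O)C(C)(C)O[C@H]3CC2
F3 | step 7 | (3S,5aR,8aS)-2,2,5a-trimethyl-6-(oxiran-2-yl)octahydro-2H-cyclopenta[b]oxepine-3,6-diol (epimers at C6 and oxirane carbon) | C1OC1C2(O)[C@]3(C)CC[C@H](O)C(C)(C)O[C@H]3CC2
F4 | step 19 | C5′ tertiary hydroperoxide of 29 (C6′=C7′ alkene retained, C5′ epimers) | CC1=CC[C@@H]2[C@@](C)(O)CCC(C)(C)[C@@H]2C1(OO)CC[C@H]3[C@]4(C)CC[C@H](O)C(C)(C)O[C@H]4CC[C@]3(C)O
F5 | step 19 | C7′ epimer of 30 | CC1=C(CC[C@H]2[C@]3(C)CC[C@H](O)C(C)(C)O[C@H]3CC[C@]2(C)O)[C@@H]2[C@H](C[C@@H]1OO)[C@@](C)(O)CCC2(C)C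
F6 | step 9 | (4aS,8aR)-4,4,6-trimethyl-3,4,4a,5,8,8a-hexahydronaphthalen-1(2H)-one | CC1=CC[C@H]2C(=O)CCC(C)(C)[C@H]2C1
F7 | step 9 | (4aS,8aR)-4,4,6-trimethyl-1,2,3,4,4a,5,8,8a-octahydronaphthalen-1-ol | CC1=CC[C@H]2C(O)CCC(C)(C)[C@H]2C1
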